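**Assumption:** the target has no stereocentre, and the biaryl axis is not configurationally stable (both ortho positions on the chromene ring are H), so it is achiral. "Single enantiomer" is taken to mean the constitution exactly as drawn; no stereocontrol is needed.

## Retrosynthetic overview

1. Target ⇐ tris-MOM ether 10 by a final non-protic global deprotection.
2. 10 ⇐ one Pd/norbornene three-component coupling (new) that forms the biaryl bond and both aryl–prenyl bonds around C1′ of the catechol ring, from aryl iodide 8, prenyl chloride 9 and chromenyl boronate 5.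
3. 5 ⇐ 7-bromo-2,2-dimethylchromen-5-ol 3 (MOM protection, Miyaura borylation); 3 ⇐ 5-bromoresorcinol 1 + prenal 2 by formal [3+3] chromenylation.
4. 8 ⇐ 4-bromocatechol 6 (MOM protection, Br→I).
5. Ring order: both benzene rings are purchased; the pyran ring is the only ring made (step 1); the biaryl axis and prenyl groups come last.

## Route

**Step 1**
Reactants: 1, 5-bromobenzene-1,3-diol (5-bromoresorcinol); 2, 3-methylbut-2-enal (prenal)
Product: 3, 7-bromo-2,2-dimethyl-2H-chromen-5-ol
Conditions: 2 (1.05 equiv), ethylenediammonium diacetate (20 mol %), toluene, reflux (Dean–Stark)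
Reagents that add atoms: none (all product atoms come from 1 and 2; water is lost)
Why: Amine-catalysed Knoevenagel-type C-alkylation at the carbon between the two OH groups (the usual site for 5-substituted resorcinols), dehydration to an o-quinone methide and oxa-6π electrocyclisation (formal [3+3] chromenylation) give the 5-hydroxy-7-bromo isomer.

**Step 2**
Reactants: 3, 7-bromo-2,2-dimethyl-2H-chromen-5-ol
Product: 4, 7-bromo-5-(methoxymethoxy)-2,2-dimethyl-2H-chromene
Conditions: MOMCl, i-Pr2NEt, CH2Cl2, 0 °C → rt
Reagents that add atoms: chloromethyl methyl ether (MOMCl), COCCl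
Why: Standard O-alkylation of the single phenol (MOM protection); it prevents O-prenylation and boronate problems later.

**Step 3**
Reactants: 4, 7-bromo-5-(methoxymethoxy)-2,2-dimethyl-2H-chromene
Product: 5, 2-[5-(methoxymethoxy)-2,2-dimethyl-2H-chromen-7-yl]-4,4,5,5-tetramethyl-1,3,2-dioxaborolane
Conditions: B2pin2, Pd(dppf)Cl2 (3 mol %), KOAc, 1,4-dioxane, 85 °C
Reagents that add atoms: bis(pinacolato)diboron, CC1(C)OB(OC1(C)C)B1OC(C)(C)C(C)(C)O1
Why: Miyaura borylation of an unhindered aryl bromide; KOAc suppresses Suzuki homocoupling, and the chromene olefin and MOM ether are inert.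

**Step 4**
Reactants: 6, 4-bromobenzene-1,2-diol (4-bromocatechol)
Product: 7, 4-bromo-1,2-bis(methoxymethoxy)benzene
Conditions: MOMCl (3 equiv), i-Pr2NEt, CH2Cl2, 0 °C → rt, under N2
Reagents that add atoms: chloromethyl methyl ether (MOMCl), COCCl
Why: Standard double MOM protection; MOM is small next to the ring, which matters for the later C–H palladation beside the oxygen.

**Step 5**
Reactants: 7, 4-bromo-1,2-bis(methoxymethoxy)benzene
Product: 8, 4-iodo-1,2-bis(methoxymethoxy)benzene
Conditions: n-BuLi, THF, −78 °C, 15 min; then I2, −78 °C → rt
Reagents that add atoms: iodine, II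
Why: Bromine–lithium exchange at −78 °C is much faster than MOM-directed ortho-lithiation, and iodine quench gives the aryl iodide needed for fast oxidative addition in Pd/norbornene chemistry.

**Step 6 (key step, new)**
Reactants: 8, 4-iodo-1,2-bis(methoxymethoxy)benzene; 9, 1-chloro-3-methylbut-2-ene (prenyl chloride, 4 equiv, 2 incorporated); 5, chromenyl pinacol boronate (1.3 equiv)
Product: 10, 7-[3,4-bis(methoxymethoxy)-2,6-bis(3-methylbut-2-en-1-yl)phenyl]-5-(methoxymethoxy)-2,2-dimethyl-2H-chromene
Conditions: Pd(OAc)2 (10 mol %), P(2-furyl)3 (20 mol %), norbornene (2 equiv), K2CO3, DMF/H2O (20:1), 50 °C, Ar; 9 added in portions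
Reagents that add atoms: none (all product atoms come from 8, 9 and 5; norbornene is a mediator and is extruded)
Why: Proposed new method: a Catellani-type ortho,ortho′-C–H diprenylation with ipso Suzuki termination. ArPd(II)I from 8 inserts norbornene and closes to the aryl–norbornyl palladacycle; its nucleophilic Pd(II) attacks the primary carbon of prenyl chloride by SN2 (the gem-dimethyl terminus blocks SN2′) to give a Pd(IV) prenyl species that reductively eliminates the linear aryl–CH2CH=CMe2 bond; the same sequence at the second ortho C–H, sterically driven norbornene extrusion, and transmetalation with unhindered 5 then close the cycle, and because both ortho positions are functionalised there is no regiochemical question. The closest known reaction type is the Pd/norbornene (Catellani–Suzuki) synthesis of 2,6-dialkyl-1,1′-biaryls from aryl iodides, primary alkyl bromides and arylboronic acids, together with stoichiometric oxidative addition of allyl bromide to such palladacycles. The new problem is Pd(0) ionising the allylic electrophile; the design counters this with the chloride of a trisubstituted alkene (slow η3 formation), a weakly donating phosphine and a high ArI concentration.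

**Step 7**
Reactants: 10, tris-MOM ether
Product: 11, clusiachromene D, 4-(5-hydroxy-2,2-dimethyl-2H-chromen-7-yl)-3,5-bis(3-methylbut-2-en-1-yl)benzene-1,2-diol
Conditions: TMSOTf (9 equiv), 2,2′-bipyridyl (12 equiv), MeCN, 0 °C → rt; then H2O, rt (degassed work-up)
Reagents that add atoms: none (the aryl oxygens are retained; transient O–SiMe3 groups are hydrolysed)
Why: Buffered silyl-triflate MOM cleavage converts aryl MOM ethers to aryl TMS ethers that hydrolyse on work-up; this avoids the Brønsted acid that would cyclise ortho-prenyl phenols to chromans or hydrate the chromene.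

## Compound list

1 | 5-bromobenzene-1,3-diol | Oc1cc(O)cc(Br)c1 | starting material
2 | 3-methylbut-2-enal | CC(C)=CC=O | starting material
3 | 7-bromo-2,2-dimethyl-2H-chromen-5-ol | Oc1cc(Br)cc2OC(C)(C)C=Cc12 | intermediate
4 | 7-bromo-5-(methoxymethoxy)-2,2-dimethyl-2H-chromene | COCOc1cc(Br)cc2OC(C)(C)C=Cc12 | intermediate
5 | 2-[5-(methoxymethoxy)-2,2-dimethyl-2H-chromen-7-yl]-4,4,5,5-tetramethyl-1,3,2-dioxaborolane | COCOc1cc(B3OC(C)(C)C(C)(C)O3)cc2OC(C)(C)C=Cc12 | intermediate
6 | 4-bromobenzene-1,2-diol | Oc1ccc(Br)cc1O | starting material
7 | 4-bromo-1,2-bis(methoxymethoxy)benzene | COCOc1ccc(Br)cc1OCOC | intermediate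
8 | 4-iodo-1,2-bis(methoxymethoxy)benzene | COCOc1ccc(I)cc1OCOC | intermediate
9 | 1-chloro-3-methylbut-2-ene | CC(C)=CCCl | starting material
10 | 7-[3,4-bis(methoxymethoxy)-2,6-bis(3-methylbut-2-en-1-yl)phenyl]-5-(methoxymethoxy)-2,2-dimethyl-2H-chromene | CC(C)=CCc1cc(OCOC)c(OCOC)c(CC=C(C)C)c1-c1cc(OCOC)c2c(c1)OC(C)(C)C=C2 | intermediate
11 | clusiachromene D | CC(C)=CCc1cc(O)c(O)c(CC=C(C)C)c1-c1cc(O)c2c(c1)OC(C)(C)C=C2 | target

## Summary

Total steps: 7. Longest linear sequence: 5 (steps 1 → 2 → 3 → 6 → 7); the iodide branch is 2 steps (4, 5) before the convergent step.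

Steps most likely to fail:

1. **Step 6 (proposed new step).** Risks: Pd(0) ionises prenyl chloride, giving prenyl–aryl Suzuki by-product and catalyst sequestration; the second C–H palladation next to OMOM is slow, giving mono-prenyl or norbornene-containing products; branched (reverse-prenyl) isomers form.
   Fallback (known chemistry): ordinary Suzuki–Miyaura coupling of 5 with 5-bromo-2-(methoxymethoxy)phenol (from 5-bromosalicylaldehyde by MOM protection and Dakin oxidation; its free OH is the future C3′–OH). Both prenyls are then delivered from that oxygen by aromatic Claisen chemistry: first the 1,1-dimethylpropargyl ether, Lindlar reduction and [3,3] shift of the 1,1-dimethylallyl ether to C2′; then O-prenylation and thermal para-Claisen–Cope to C6′; then step 7.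

2. **Step 1.** Risks: the regioisomeric 5-bromo-7-hydroxychromene and bis-annulation on the electron-poorer bromoresorcinol.
   Fallback: a regiodefined route from 4-bromo-2,6-dihydroxybenzaldehyde (by demethylation of 4-bromo-2,6-dimethoxybenzaldehyde), where the aldehyde carbon already sits between the two oxygens. Petasis-type condensation with 2-methylprop-1-enylboronic acid and a secondary amine, with cyclisation, gives 3 as a single regioisomer.

3. **Step 7.** Risks: incomplete cleavage of three MOM groups, or Lewis-acid-triggered chroman formation from the ortho-prenyl catechol.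
   Fallback: change the protecting-group strategy rather than the acid. Carry all three phenols as SEM ethers (SEMCl in steps 2 and 4; similar size next to the ring) and unmask with fluoride (TBAF/DMPU), so no electrophilic activator meets the prenyl or chromene groups.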